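**Retrosynthetic overview**
1. Digriseophene A (13) is a homodimer. Its only sp3 ring-linking carbon is the CH2 that joins C3 of ring A (the 2,6-dihydroxy-4-methoxybenzoyl, phloroglucinol-type ring) of one half to C3 of ring A of the other half.
2. Both Ar–CH2 bonds are cut at once. This gives two molecules of the unprotected benzophenone 10 (griseophenone C) and formaldehyde, joined in a biomimetic dimerisation through ortho-quinone methide 12.
3. 10 comes from tris-MOM ketone 9 and carbinol 8. The ring A C1–C(carbinol) bond is cut to aryllithium 6 (ortho-lithiation of 2 between its two OMOM groups) and aldehyde 5.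
4. 2 comes from 5-methoxyresorcinol (1). 5 comes from 2,4-dihydroxy-6-methylbenzaldehyde (3). No ring is constructed; all four benzene rings are bought.

Key step: step 7

Remark: the target has no stereocentre and no configurationally stable axis, so it is achiral and the route needs no stereocontrol.

**Step 1**
Reactants: 1 5-methoxyresorcinol (3,5-dihydroxyanisole)
Product: 2 1-methoxy-3,5-bis(methoxymethoxy)benzene
Conditions: NaH (2.4 equiv), MOMCl (2.4 equiv), DMF, 0 °C → rt
Reagents that add atoms: chloromethyl methyl ether (MOMCl), COCCl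
Why: Williamson-type O-alkylation of both phenoxides with an α-chloro ether should give the bis-acetal, whose OMOM groups later direct the ortho-lithiation.

**Step 2**
Reactants: 3 2,4-dihydroxy-6-methylbenzaldehyde
Product: 4 2-hydroxy-4-(methoxymethoxy)-6-methylbenzaldehyde
Conditions: MOMCl (1.1 equiv), K2CO3 (1.5 equiv), acetone, 0 °C → rt
Reagents that add atoms: chloromethyl methyl ether (MOMCl), COCCl
Why: Chemoselective Williamson O-alkylation, because the 2-OH is held in a hydrogen bond to the formyl group and the free, more acidic 4-OH should react alone.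

**Step 3**
Reactants: 4 2-hydroxy-4-(methoxymethoxy)-6-methylbenzaldehyde
Product: 5 2-methoxy-4-(methoxymethoxy)-6-methylbenzaldehyde
Conditions: MeI (2 equiv), K2CO3 (2 equiv), DMF, 40 °C
Reagents that add atoms: iodomethane, CI
Why: Williamson methylation of the remaining chelated phenol should proceed under these more forcing polar aprotic conditions, which the acetal and the aldehyde tolerate.

**Step 4**
Reactants: 2 1-methoxy-3,5-bis(methoxymethoxy)benzene; 5 2-methoxy-4-(methoxymethoxy)-6-methylbenzaldehyde
Product: 8 rac-[4-methoxy-2,6-bis(methoxymethoxy)phenyl][2-methoxy-4-(methoxymethoxy)-6-methylphenyl]methanol, via aryllithium 6 (not isolated), via lithium alkoxide 7 (not isolated)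
Conditions: 2 (1.2 equiv), n-BuLi (1.15 equiv), THF, 0 °C; then 5 (1.0 equiv), −78 °C → rt; H2O
Reagents that add atoms: none
Why: Directed ortho-metalation should occur at C2 of 2, the carbon flanked by two chelating OMOM groups (a stronger director pair than OMOM/OMe at C4 and C6), and 1,2-addition of 6 to the non-enolisable aldehyde 5 gives the diaryl carbinol, whose new stereocentre forms racemic and is erased in step 5.

**Step 5**
Reactants: 8 rac-[4-methoxy-2,6-bis(methoxymethoxy)phenyl][2-methoxy-4-(methoxymethoxy)-6-methylphenyl]methanol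
Product: 9 [4-methoxy-2,6-bis(methoxymethoxy)phenyl][2-methoxy-4-(methoxymethoxy)-6-methylphenyl]methanone
Conditions: IBX (1.5 equiv), EtOAc, 75 °C
Reagents that add atoms: none
Why: Hypervalent iodine(V) oxidation of a doubly benzylic secondary alcohol under essentially neutral conditions should give the diaryl ketone and leave the three acetals intact.

**Step 6**
Reactants: 9 [4-methoxy-2,6-bis(methoxymethoxy)phenyl][2-methoxy-4-(methoxymethoxy)-6-methylphenyl]methanone
Product: 10 griseophenone C [(2,6-dihydroxy-4-methoxyphenyl)(4-hydroxy-2-methoxy-6-methylphenyl)methanone]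
Conditions: conc. HCl (cat.), MeOH (0.02 M), 45 °C
Reagents that add atoms: none
Why: Acid-catalysed methanolysis (transacetalisation) of the three MOM ethers should free the phenols, while the large excess of methanol captures the methoxymethyl fragment as dimethoxymethane and the aryl methyl ethers stay intact.

**Step 7**
Reactants: 10 griseophenone C (two molecules per formaldehyde)
Product: 13 digriseophene A, via hydroxymethyl adduct 11 (not isolated), via ortho-quinone methide 12 (not isolated)
Conditions: 37% aq. CH2O (0.45 equiv, slow addition), K2CO3 (0.2 equiv), THF–H2O 1:1, 0 °C → rt; then 1 M HCl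
Reagents that add atoms: formaldehyde, C=O
Why: Base-mediated hydroxymethylation (Lederer–Manasse reaction) of the ring-A phenoxide of 10 at C3 gives 11, which loses hydroxide to ortho-quinone methide 12, and a second ring-A phenoxide of 10 adds through its C3 in a Michael reaction and rearomatises, so that both Ar–CH2 bonds are formed in one flask. The closest known reaction type is the formaldehyde-mediated methylene bridging of acylphloroglucinols, a special case of the phenol–formaldehyde condensation. No ring is closed and no stereocentre is formed, the product being achiral. The step needs selectivity for ring A over ring B, and this rests on the substrate: C3 and C5 of ring A are each ortho or para to three oxygen donors (2-OH, 4-OMe, 6-OH), whereas C3' and C5' of ring B are activated by only two oxygens and a methyl group. The site on ring A is not in doubt, because C3 and C5 are equivalent by the local symmetry of the 2,6-dihydroxy-4-methoxybenzoyl ring. Bridging beyond the dimer at the remaining C5–H positions is held back by using formaldehyde as the limiting reagent, added slowly to an excess of 10, with recovery of unreacted 10.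

**Compound list**
1 | 5-methoxyresorcinol (3,5-dihydroxyanisole) | COc1cc(O)cc(O)c1 | starting material
2 | 1-methoxy-3,5-bis(methoxymethoxy)benzene | COCOc1cc(OC)cc(OCOC)c1 | intermediate
3 | 2,4-dihydroxy-6-methylbenzaldehyde | Cc1cc(O)cc(O)c1C=O | starting material
4 | 2-hydroxy-4-(methoxymethoxy)-6-methylbenzaldehyde | Cc1cc(OCOC)cc(O)c1C=O | intermediate
5 | 2-methoxy-4-(methoxymethoxy)-6-methylbenzaldehyde | Cc1cc(OCOC)cc(OC)c1C=O | intermediate
6 | [4-methoxy-2,6-bis(methoxymethoxy)phenyl]lithium | [Li]c1c(OCOC)cc(OC)cc1OCOC | intermediate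
7 | lithium [4-methoxy-2,6-bis(methoxymethoxy)phenyl][2-methoxy-4-(methoxymethoxy)-6-methylphenyl]methanolate (racemic) | [Li]OC(c1c(OCOC)cc(OC)cc1OCOC)c1c(C)cc(OCOC)cc1OC | intermediate
8 | rac-[4-methoxy-2,6-bis(methoxymethoxy)phenyl][2-methoxy-4-(methoxymethoxy)-6-methylphenyl]methanol | OC(c1c(OCOC)cc(OC)cc1OCOC)c1c(C)cc(OCOC)cc1OC | intermediate
9 | [4-methoxy-2,6-bis(methoxymethoxy)phenyl][2-methoxy-4-(methoxymethoxy)-6-methylphenyl]methanone | O=C(c1c(OCOC)cc(OC)cc1OCOC)c1c(C)cc(OCOC)cc1OC | intermediate
10 | griseophenone C, (2,6-dihydroxy-4-methoxyphenyl)(4-hydroxy-2-methoxy-6-methylphenyl)methanone | COc1cc(O)c(C(=O)c2c(C)cc(O)cc2OC)c(O)c1 | intermediate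
11 | [2,6-dihydroxy-3-(hydroxymethyl)-4-methoxyphenyl](4-hydroxy-2-methoxy-6-methylphenyl)methanone | COc1cc(O)c(C(=O)c2c(C)cc(O)cc2OC)c(O)c1CO | intermediate
12 | 3-hydroxy-2-(4-hydroxy-2-methoxy-6-methylbenzoyl)-5-methoxy-6-methylidenecyclohexa-2,4-dien-1-one | C=C1C(=O)C(C(=O)c2c(C)cc(O)cc2OC)=C(O)C=C1OC | intermediate
13 | digriseophene A, [methylenebis(2,4-dihydroxy-6-methoxy-3,1-phenylene)]bis[(4-hydroxy-2-methoxy-6-methylphenyl)methanone] | COc1cc(O)c(C(=O)c2c(C)cc(O)cc2OC)c(O)c1Cc1c(OC)cc(O)c(C(=O)c2c(C)cc(O)cc2OC)c1O | target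

**Step count**
Total steps: 7. Longest linear sequence: 6 steps (3 → 4 → 5 → 8 → 9 → 10 → 13).

**Steps most likely to fail**

Step 7. After the first bridge each ring A still carries an activated C5–H, so hydroxymethylation and bridging may run on to trimers and oligomers. Ring B carbons may also compete for the quinone methide. The fallback sets out from 10 and comes back at 13. It attaches the one-carbon electrophile to one monomer first and forms the second C–C bond in a separate stage. Mannich reaction of 10 with dimethylmethyleneiminium iodide (1.0 equiv, CH2Cl2, rt) should give [3-[(dimethylamino)methyl]-2,6-dihydroxy-4-methoxyphenyl](4-hydroxy-2-methoxy-6-methylphenyl)methanone F1, which can be purified so that each molecule carries exactly one benzylic electrophilic carbon on ring A. Heating F1 with an excess of 10 (3 equiv, dioxane, 100 °C) should expel dimethylamine, regenerate ortho-quinone methide 12 at low stationary concentration and trap it with 10 to give 13. The excess of 10 is recovered.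

Step 6. The methoxymethyl cations released on acidolysis are formaldehyde equivalents. They may alkylate the freed, strongly nucleophilic ring A, which would cause premature and uncontrolled methylene bridging. The fallback sets out from 1 and 3 and comes back at 10. It changes the acetal to one that cannot deliver a one-carbon electrophile.
- 1 with 3,4-dihydro-2H-pyran (PPTS, CH2Cl2) should give 1-methoxy-3,5-bis(tetrahydro-2H-pyran-2-yloxy)benzene F2, a diastereomer mixture of no consequence.
- 3 under the same conditions should react only at the non-chelated 4-OH to give 2-hydroxy-6-methyl-4-(tetrahydro-2H-pyran-2-yloxy)benzaldehyde F3.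
- Methylation of F3 (MeI, K2CO3, DMF) gives 2-methoxy-6-methyl-4-(tetrahydro-2H-pyran-2-yloxy)benzaldehyde F4.
- Ortho-lithiation of F2 between its two OTHP groups (n-BuLi, THF, 0 °C) gives [4-methoxy-2,6-bis(tetrahydro-2H-pyran-2-yloxy)phenyl]lithium F5.
- F5 adds to F4 through the lithium alkoxide F6 to give, after water quench, [4-methoxy-2,6-bis(tetrahydro-2H-pyran-2-yloxy)phenyl][2-methoxy-6-methyl-4-(tetrahydro-2H-pyran-2-yloxy)phenyl]methanol F7.
- IBX oxidation gives [4-methoxy-2,6-bis(tetrahydro-2H-pyran-2-yloxy)phenyl][2-methoxy-6-methyl-4-(tetrahydro-2H-pyran-2-yloxy)phenyl]methanone F8.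
- PPTS in MeOH at rt should then release 10 together with 2-methoxytetrahydropyran, which does not act as a bridging electrophile.

Step 4. Metalation may not be confined to C2 of 2. Lithiation at C4/C6, between OMOM and OMe, would give regioisomeric carbinols that are hard to separate. The fallback sets out from 3 and from commercial phloroglucinol F9, and comes back at 10. It fixes the site of metalation by symmetry and introduces the 4-OMe group afterwards.
- Phloroglucinol F9 (NaH, MOMCl, DMF) gives 1,3,5-tris(methoxymethoxy)benzene F10, in which all three ring C–H are equivalent.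
- 3 is benzylated at the 4-OH (BnBr, K2CO3, acetone) to 4-(benzyloxy)-2-hydroxy-6-methylbenzaldehyde F11.
- Methylation of F11 (MeI, K2CO3, DMF) gives 4-(benzyloxy)-2-methoxy-6-methylbenzaldehyde F12.
- Lithiation of F10 (n-BuLi, THF, 0 °C) gives [2,4,6-tris(methoxymethoxy)phenyl]lithium F13.
- F13 adds to F12 through the lithium alkoxide F14 to give [4-(benzyloxy)-2-methoxy-6-methylphenyl][2,4,6-tris(methoxymethoxy)phenyl]methanol F15.
- IBX oxidation gives [4-(benzyloxy)-2-methoxy-6-methylphenyl][2,4,6-tris(methoxymethoxy)phenyl]methanone F16.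
- HCl in MeOH gives [4-(benzyloxy)-2-methoxy-6-methylphenyl](2,4,6-trihydroxyphenyl)methanone F17.
- Me2SO4 (1.0 equiv), K2CO3, acetone should methylate only the 4-OH para to the carbonyl, because the 2- and 6-OH are hydrogen-bonded to the ketone. This gives [4-(benzyloxy)-2-methoxy-6-methylphenyl](2,6-dihydroxy-4-methoxyphenyl)methanone F18.
- Hydrogenolysis (H2, Pd/C, EtOAc) removes the benzyl group to give 10.

**Further compounds**
F1 | step 7 | [3-[(dimethylamino)methyl]-2,6-dihydroxy-4-methoxyphenyl](4-hydroxy-2-methoxy-6-methylphenyl)methanone | COc1cc(O)c(C(=O)c2c(C)cc(O)cc2OC)c(O)c1CN(C)C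
F2 | step 6 | 1-methoxy-3,5-bis(tetrahydro-2H-pyran-2-yloxy)benzene (diastereomer mixture) | COc1cc(OC2CCCCO2)cc(OC2CCCCO2)c1
F3 | step 6 | 2-hydroxy-6-methyl-4-(tetrahydro-2H-pyran-2-yloxy)benzaldehyde (racemic) | Cc1cc(OC2CCCCO2)cc(O)c1C=O
F4 | step 6 | 2-methoxy-6-methyl-4-(tetrahydro-2H-pyran-2-yloxy)benzaldehyde (racemic) | Cc1cc(OC2CCCCO2)cc(OC)c1C=O
F5 | step 6 | [4-methoxy-2,6-bis(tetrahydro-2H-pyran-2-yloxy)phenyl]lithium (diastereomer mixture) | [Li]c1c(OC2CCCCO2)cc(OC)cc1OC1CCCCO1
F6 | step 6 | lithium [4-methoxy-2,6-bis(tetrahydro-2H-pyran-2-yloxy)phenyl][2-methoxy-6-methyl-4-(tetrahydro-2H-pyran-2-yloxy)phenyl]methanolate (diastereomer mixture) | [Li]OC(c1c(OC2CCCCO2)cc(OC)cc1OC1CCCCO1)c1c(C)cc(OC2CCCCO2)cc1OC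
F7 | step 6 | [4-methoxy-2,6-bis(tetrahydro-2H-pyran-2-yloxy)phenyl][2-methoxy-6-methyl-4-(tetrahydro-2H-pyran-2-yloxy)phenyl]methanol (diastereomer mixture) | OC(c1c(OC2CCCCO2)cc(OC)cc1OC1CCCCO1)c1c(C)cc(OC2CCCCO2)cc1OC
F8 | step 6 | [4-methoxy-2,6-bis(tetrahydro-2H-pyran-2-yloxy)phenyl][2-methoxy-6-methyl-4-(tetrahydro-2H-pyran-2-yloxy)phenyl]methanone (diastereomer mixture) | O=C(c1c(OC2CCCCO2)cc(OC)cc1OC1CCCCO1)c1c(C)cc(OC2CCCCO2)cc1OC
F9 | step 4 | phloroglucinol (benzene-1,3,5-triol) | Oc1cc(O)cc(O)c1
F10 | step 4 | 1,3,5-tris(methoxymethoxy)benzene | COCOc1cc(OCOC)cc(OCOC)c1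
F11 | step 4 | 4-(benzyloxy)-2-hydroxy-6-methylbenzaldehyde | Cc1cc(OCc2ccccc2)cc(O)c1C=O
F12 | step 4 | 4-(benzyloxy)-2-methoxy-6-methylbenzaldehyde | Cc1cc(OCc2ccccc2)cc(OC)c1C=O
F13 | step 4 | [2,4,6-tris(methoxymethoxy)phenyl]lithium | [Li]c1c(OCOC)cc(OCOC)cc1OCOC
F14 | step 4 | lithium [4-(benzyloxy)-2-methoxy-6-methylphenyl][2,4,6-tris(methoxymethoxy)phenyl]methanolate (racemic) | [Li]OC(c1c(OCOC)cc(OCOC)cc1OCOC)c1c(C)cc(OCc2ccccc2)cc1OC
F15 | step 4 | rac-[4-(benzyloxy)-2-methoxy-6-methylphenyl][2,4,6-tris(methoxymethoxy)phenyl]methanol | OC(c1c(OCOC)cc(OCOC)cc1OCOC)c1c(C)cc(OCc2ccccc2)cc1OC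
F16 | step 4 | [4-(benzyloxy)-2-methoxy-6-methylphenyl][2,4,6-tris(methoxymethoxy)phenyl]methanone | O=C(c1c(OCOC)cc(OCOC)cc1OCOC)c1c(C)cc(OCc2ccccc2)cc1OC
F17 | step 4 | [4-(benzyloxy)-2-methoxy-6-methylphenyl](2,4,6-trihydroxyphenyl)methanone | O=C(c1c(O)cc(O)cc1O)c1c(C)cc(OCc2ccccc2)cc1OC
F18 | step 4 | [4-(benzyloxy)-2-methoxy-6-methylphenyl](2,6-dihydroxy-4-methoxyphenyl)methanone | COc1cc(O)c(C(=O)c2c(C)cc(OCc3ccccc3)cc2OC)c(O)c1
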